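**Retrosynthetic overview**
- 12 ⇐ 11: one hydrogenation turns the C≡C unit into the CH2CH2 bridge and frees the three phenols.
- 11 ⇐ 6 + 8 + 7: the strategy rests on C1 of ring A, which lies between the benzylated carbons C2 and C6 and carries a two-carbon bridge ending on an aryl carbon of ring B. At the alkyne level that bridge is linear acetylene, so C1–Cα and Cβ–C(ring B) are cut as two Sonogashira bonds.
- 6 ⇐ 3 + 2 × 5: both ArCH2–ring A bonds come from a double Negishi coupling at the two iodides of 3; 3 ⇐ 2 ⇐ 1 by diiodination and O-benzylation.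
- No ring is formed at any stage: the four benzene rings come from 1, 4 (twice) and 7.

Key step: step 4

Remark: the target has no stereogenic centre, axis or double bond, so no stereocontrol is needed and no step creates a stereocentre.

**Step 1**
Reactants: 1 3-bromo-5-methoxyphenol
Product: 2 1-(benzyloxy)-3-bromo-5-methoxybenzene
Conditions: BnBr (1.1 equiv), K2CO3, DMF, rt
Reagents that add atoms: benzyl bromide, BrCc1ccccc1
Why: Williamson ether synthesis, in which the phenoxide of 1 is alkylated at oxygen while the aryl bromide and the methyl ether are inert to carbonate in DMF.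

**Step 2**
Reactants: 2 1-(benzyloxy)-3-bromo-5-methoxybenzene
Product: 3 1-(benzyloxy)-3-bromo-2,4-diiodo-5-methoxybenzene
Conditions: NIS (2.2 equiv), TFA (cat.), MeCN, 0 °C to rt, dark
Reagents that add atoms: N-iodosuccinimide, O=C1CCC(=O)N1I
Why: Electrophilic aromatic iodination, in which each carbon flanking bromine is para to one alkoxy group and ortho to the other (the pattern that takes two halogens in 1-substituted 3,5-dialkoxybenzenes), whereas the carbon between the oxygens is ortho to both and should react last, so two equivalents of NIS should stop at the 2,4-diiodide.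

**Step 3**
Reactants: 3 1-(benzyloxy)-3-bromo-2,4-diiodo-5-methoxybenzene; 4 4-(benzyloxy)benzyl chloride (2.5 equiv)
Product: 6 1-(benzyloxy)-2,4-bis[4-(benzyloxy)benzyl]-3-bromo-5-methoxybenzene, via 4-(benzyloxy)benzylzinc chloride 5 (not isolated)
Conditions: 4, Zn dust, LiCl, THF, rt; then 3, Pd2(dba)3 (2.5 mol%), P(2-furyl)3 (10 mol%), THF, rt to 50 °C
Reagents that add atoms: none
Why: Negishi cross-coupling, in which zinc inserts into the benzylic C–Cl bond of 4 and Pd(0)/tri(2-furyl)phosphine adds to the two C–I bonds much faster than to the C–Br bond, which is shielded first by the iodines and then by the new benzyl groups, so both iodides should be replaced and the bromide kept for step 4.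

**Step 4**
Reactants: 6 1-(benzyloxy)-2,4-bis[4-(benzyloxy)benzyl]-3-bromo-5-methoxybenzene (1.0 equiv); 7 3-iodoanisole (1.3 equiv); 8 ethynyltrimethylsilane (1.35 equiv)
Product: 11 1-(benzyloxy)-2,4-bis[4-(benzyloxy)benzyl]-5-methoxy-3-[(3-methoxyphenyl)ethynyl]benzene, via 3-[(trimethylsilyl)ethynyl]anisole 9 (not isolated), via 3-ethynylanisole 10 (not isolated)
Conditions: 7, 8, Pd(PhCN)2Cl2 (5 mol%), [HP(t-Bu)3]BF4 (10 mol%), CuI (5 mol%), i-Pr2NH (3 equiv), degassed 1,4-dioxane, rt; then Ar purge, 6, TBAF (1 M in THF, 1.4 equiv, added over 3 h), 70 °C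
Reagents that add atoms: none
Why: Two Sonogashira couplings are run in one flask with desilylation in between, the known one-pot route to unsymmetrical diarylalkynes: Pd(0) first inserts into the C–I bond of 7 at room temperature and the copper acetylide of 8 gives 9, while the hindered C–Br bond of 6 and the C–Si bond are untouched. Fluoride then releases 10 slowly as its copper acetylide, and Pd(0) bearing one P(t-Bu)3, the ligand class used for 2,6-dialkyl aryl bromides, inserts into C1–Br of 6 at 70 °C; transmetalation of the linear acetylide and reductive elimination form C1–Cα. No ring is closed and no stereocentre is formed. The selectivity needed is iodide before bromide and one aryl group per alkyne terminus: the reactivity gap between an unhindered aryl iodide and a di-ortho-benzylated bromide secures the first, and the silyl cap on 8 secures the second. Slow fluoride addition and exclusion of oxygen keep free 10 low and suppress Glaser dimerisation, and an amine base rather than carbonate or carboxylate disfavours C–H arylation of the flanking benzyl rings.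

**Step 5**
Reactants: 11 1-(benzyloxy)-2,4-bis[4-(benzyloxy)benzyl]-5-methoxy-3-[(3-methoxyphenyl)ethynyl]benzene
Product: 12 2,4-bis(4-hydroxybenzyl)-5-methoxy-3-[2-(3-methoxyphenyl)ethyl]phenol (the target)
Conditions: H2 (3 atm), 10% Pd/C, EtOAc–MeOH (1:1), rt
Reagents that add atoms: none
Why: Catalytic hydrogenation and hydrogenolysis over Pd/C should saturate the diaryl alkyne to the CH2CH2 bridge via the cis-stilbene and cleave the three benzylic C–O bonds, while the aryl methyl ethers and the diarylmethane C–C bonds are stable.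

**Compound list**
1 | 3-bromo-5-methoxyphenol | COc1cc(O)cc(Br)c1 | starting material
2 | 1-(benzyloxy)-3-bromo-5-methoxybenzene | COc1cc(Br)cc(OCc2ccccc2)c1 | intermediate
3 | 1-(benzyloxy)-3-bromo-2,4-diiodo-5-methoxybenzene | COc1cc(OCc2ccccc2)c(I)c(Br)c1I | intermediate
4 | 4-(benzyloxy)benzyl chloride [1-(benzyloxy)-4-(chloromethyl)benzene] | ClCc1ccc(OCc2ccccc2)cc1 | starting material
5 | [4-(benzyloxy)benzyl]zinc chloride (formed in the flask) | Cl[Zn]Cc1ccc(OCc2ccccc2)cc1 | intermediate
6 | 1-(benzyloxy)-2,4-bis[4-(benzyloxy)benzyl]-3-bromo-5-methoxybenzene | COc1cc(OCc2ccccc2)c(Cc2ccc(OCc3ccccc3)cc2)c(Br)c1Cc1ccc(OCc2ccccc2)cc1 | intermediate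
7 | 3-iodoanisole | COc1cccc(I)c1 | starting material
8 | ethynyltrimethylsilane | C#C[Si](C)(C)C | starting material
9 | 3-[(trimethylsilyl)ethynyl]anisole (formed in the flask) | COc1cccc(C#C[Si](C)(C)C)c1 | intermediate
10 | 3-ethynylanisole (formed in the flask) | COc1cccc(C#C)c1 | intermediate
11 | 1-(benzyloxy)-2,4-bis[4-(benzyloxy)benzyl]-5-methoxy-3-[(3-methoxyphenyl)ethynyl]benzene | COc1cccc(C#Cc2c(Cc3ccc(OCc4ccccc4)cc3)c(OCc3ccccc3)cc(OC)c2Cc2ccc(OCc3ccccc3)cc2)c1 | intermediate
12 | 2,4-bis(4-hydroxybenzyl)-5-methoxy-3-[2-(3-methoxyphenyl)ethyl]phenol | COc1cccc(CCc2c(Cc3ccc(O)cc3)c(O)cc(OC)c2Cc2ccc(O)cc2)c1 | target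

**Totals**
Total step count: 5. Longest linear sequence: 5 steps (1 → 2 → 3 → 6 → 11 → 12).

**Steps most likely to fail**

Step 4. Insertion of palladium into the C1–Br bond between two benzyl groups may be too slow. The arylacetylene released by fluoride would then be lost to oxidative dimerisation, or the arylpalladium diverted to hydrodebromination or to C–H arylation of a neighbouring benzyl ring. The fallback sets out from 6 and returns at 12; it gives up the alkyne and brings Cα in as a formyl carbon. Bromine–lithium exchange on 6 (n-BuLi, THF, −78 °C) gives [3-(benzyloxy)-2,6-bis[4-(benzyloxy)benzyl]-5-methoxyphenyl]lithium F1, which is quenched with DMF to give, after aqueous work-up, 3-(benzyloxy)-2,6-bis[4-(benzyloxy)benzyl]-5-methoxybenzaldehyde F2. Wittig olefination with the ylide from (3-methoxybenzyl)triphenylphosphonium chloride and KOt-Bu in THF gives 1-(benzyloxy)-2,4-bis[4-(benzyloxy)benzyl]-5-methoxy-3-[2-(3-methoxyphenyl)ethenyl]benzene F3 as an E/Z mixture. Hydrogenation under the conditions of step 5 saturates either alkene isomer, removes the benzyl groups and gives 12.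

Step 3. The second coupling may stall at an iodide flanked by bromine and an alkoxy group, the benzylzinc reagent may be consumed by homocoupling, or palladium may start to insert into C–Br once the iodides are gone. The fallback sets out from 3 and returns at 6; it reverses the polarity of the partners. Miyaura borylation of both C–I bonds (B2pin2, KOAc, PdCl2(dppf), dioxane, 80 °C) gives 2,2′-[4-(benzyloxy)-2-bromo-6-methoxy-1,3-phenylene]bis(4,4,5,5-tetramethyl-1,3,2-dioxaborolane) F4. Suzuki–Miyaura coupling of F4 with the benzylic chloride 4 (2.4 equiv, Pd(PPh3)4, K3PO4, toluene–H2O 10:1, 80 °C) gives 6. The benzylic C–Cl bond should react in preference to the aryl bromide, which is shielded on both sides.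

Step 2. Iodination may not stop cleanly at two iodines on the bromine-flanked carbons: attack at the carbon between the oxygens, or a third iodination, would give mixtures that are hard to separate. The fallback sets out from 1 and returns at 6; it introduces the two benzylic carbons one at a time as formyl groups.
- O-Methylation of 1 (MeI, K2CO3, acetone) gives 1-bromo-3,5-dimethoxybenzene F5.
- Vilsmeier–Haack formylation (POCl3, DMF, 90 °C) at one of the two equivalent bromine-flanked carbons gives the iminium salt [(2-bromo-4,6-dimethoxyphenyl)methylidene]dimethylammonium dichlorophosphate F6, which is hydrolysed on work-up to 2-bromo-4,6-dimethoxybenzaldehyde F7.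
- BCl3 (CH2Cl2, −78 to 0 °C) cleaves only the methyl ether chelated to the formyl group and gives 2-bromo-6-hydroxy-4-methoxybenzaldehyde F8, which differentiates the two oxygens.
- Benzylation (BnBr, K2CO3, DMF) gives 2-(benzyloxy)-6-bromo-4-methoxybenzaldehyde F9.
- Addition of 4-(benzyloxy)phenylmagnesium bromide (THF, 0 °C) gives racemic [2-(benzyloxy)-6-bromo-4-methoxyphenyl][4-(benzyloxy)phenyl]methanol F10.
- Ionic hydrogenation (Et3SiH, TFA, CH2Cl2, 0 °C) gives 1-(benzyloxy)-2-[4-(benzyloxy)benzyl]-3-bromo-5-methoxybenzene F11.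
- A second Vilsmeier–Haack formylation, at the remaining bromine-flanked carbon para to the benzyloxy group, gives the iminium salt ({4-(benzyloxy)-3-[4-(benzyloxy)benzyl]-2-bromo-6-methoxyphenyl}methylidene)dimethylammonium dichlorophosphate F12 and, after hydrolysis, 4-(benzyloxy)-3-[4-(benzyloxy)benzyl]-2-bromo-6-methoxybenzaldehyde F13.
- A second Grignard addition gives racemic {4-(benzyloxy)-3-[4-(benzyloxy)benzyl]-2-bromo-6-methoxyphenyl}[4-(benzyloxy)phenyl]methanol F14, and a second Et3SiH/TFA reduction gives 6.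

**Further compounds**
F1 | step 4 | [3-(benzyloxy)-2,6-bis[4-(benzyloxy)benzyl]-5-methoxyphenyl]lithium | [Li]c1c(Cc2ccc(OCc3ccccc3)cc2)c(OCc2ccccc2)cc(OC)c1Cc1ccc(OCc2ccccc2)cc1
F2 | step 4 | 3-(benzyloxy)-2,6-bis[4-(benzyloxy)benzyl]-5-methoxybenzaldehyde | COc1cc(OCc2ccccc2)c(Cc2ccc(OCc3ccccc3)cc2)c(C=O)c1Cc1ccc(OCc2ccccc2)cc1
F3 | step 4 | 1-(benzyloxy)-2,4-bis[4-(benzyloxy)benzyl]-5-methoxy-3-[2-(3-methoxyphenyl)ethenyl]benzene (E/Z mixture) | COc1cccc(C=Cc2c(Cc3ccc(OCc4ccccc4)cc3)c(OCc3ccccc3)cc(OC)c2Cc2ccc(OCc3ccccc3)cc2)c1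
F4 | step 3 | 2,2′-[4-(benzyloxy)-2-bromo-6-methoxy-1,3-phenylene]bis(4,4,5,5-tetramethyl-1,3,2-dioxaborolane) | COc1cc(OCc2ccccc2)c(B2OC(C)(C)C(C)(C)O2)c(Br)c1B1OC(C)(C)C(C)(C)O1
F5 | step 2 | 1-bromo-3,5-dimethoxybenzene | COc1cc(Br)cc(OC)c1
F6 | step 2 | [(2-bromo-4,6-dimethoxyphenyl)methylidene]dimethylammonium dichlorophosphate | COc1cc(Br)c(C=[N+](C)C)c(OC)c1.[O-]P(=O)(Cl)Cl
F7 | step 2 | 2-bromo-4,6-dimethoxybenzaldehyde | COc1cc(Br)c(C=O)c(OC)c1
F8 | step 2 | 2-bromo-6-hydroxy-4-methoxybenzaldehyde | COc1cc(O)c(C=O)c(Br)c1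
F9 | step 2 | 2-(benzyloxy)-6-bromo-4-methoxybenzaldehyde | COc1cc(OCc2ccccc2)c(C=O)c(Br)c1
F10 | step 2 | [2-(benzyloxy)-6-bromo-4-methoxyphenyl][4-(benzyloxy)phenyl]methanol (racemic) | COc1cc(OCc2ccccc2)c(C(O)c2ccc(OCc3ccccc3)cc2)c(Br)c1
F11 | step 2 | 1-(benzyloxy)-2-[4-(benzyloxy)benzyl]-3-bromo-5-methoxybenzene | COc1cc(OCc2ccccc2)c(Cc2ccc(OCc3ccccc3)cc2)c(Br)c1
F12 | step 2 | ({4-(benzyloxy)-3-[4-(benzyloxy)benzyl]-2-bromo-6-methoxyphenyl}methylidene)dimethylammonium dichlorophosphate | COc1cc(OCc2ccccc2)c(Cc2ccc(OCc3ccccc3)cc2)c(Br)c1C=[N+](C)C.[O-]P(=O)(Cl)Cl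
F13 | step 2 | 4-(benzyloxy)-3-[4-(benzyloxy)benzyl]-2-bromo-6-methoxybenzaldehyde | COc1cc(OCc2ccccc2)c(Cc2ccc(OCc3ccccc3)cc2)c(Br)c1C=O
F14 | step 2 | {4-(benzyloxy)-3-[4-(benzyloxy)benzyl]-2-bromo-6-methoxyphenyl}[4-(benzyloxy)phenyl]methanol (racemic) | COc1cc(OCc2ccccc2)c(Cc2ccc(OCc3ccccc3)cc2)c(Br)c1C(O)c1ccc(OCc2ccccc2)cc1
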